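**Plan**

- Retrosynthesis: the enone C=C on ring B is cut first (Wittig, back to an aryl aldehyde). Then the two neighbouring bonds on ring A, C6–O of the diaryl ether and C1–CO2H, are cut in one operation.
- Enabling feature: in ring A the aryloxy oxygen (C6) and the carboxyl carbon (C1) sit on adjacent carbons, and C1 is flanked by the C2 methoxy group. This is the pattern left when a nucleophile and an electrophile add across a C1–C6 aryne polarised by that methoxy group.
- Ring A comes from 4-hydroxy-2-methoxybenzaldehyde: isobutyl Grignard addition, then carbamate-directed silylation between OMe and O, then triflation.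
- Ring B comes from 2-methoxy-4-methylphenol: ortho-formylation, demethylation, allylation of the 3-hydroxyl, dioxolane.
- No ring is formed. The two benzene rings are joined through oxygen and the carboxyl carbon is attached in step 12; deallylation, acetal hydrolysis and Wittig olefination finish the chain.
- Stereochemistry: the single (S) carbinol centre (O > aryl > CH2 > H) comes from Corey–Bakshi–Shibata reduction of ketone 11 with the (R)-oxazaborolidine, after all strongly basic steps. The (E) alkene comes from the stabilised ylide.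

Key step: step 12

Remark: isobutylmagnesium bromide and the keto ylide 26 are taken as purchased reagents.

**Route**

Step 1
Reactants: 1 4-hydroxy-2-methoxybenzaldehyde; 2 isobutylmagnesium bromide
Product: 3 racemic 4-(1-hydroxy-3-methylbutyl)-3-methoxyphenol
Conditions: 2 (3.0 equiv), THF, 0 °C → rt; sat. aq. NH4Cl (neutral work-up, used crude)
Reagents that add atoms: none
Why: Grignard addition to an aldehyde; the first equivalent of 2 deprotonates the phenol and the excess adds to the formyl group of the magnesium phenoxide, and no stereocontrol is needed because the carbinol is oxidised in step 5.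

Step 2
Reactants: 3 racemic 4-(1-hydroxy-3-methylbutyl)-3-methoxyphenol
Product: 4 racemic 4-(1-hydroxy-3-methylbutyl)-3-methoxyphenyl N-isopropylcarbamate
Conditions: i-PrNCO (1.05 equiv), Et3N (0.2 equiv), CH2Cl2, 0 °C → rt
Reagents that add atoms: isopropyl isocyanate, CC(C)N=C=O
Why: Base-catalysed carbamoylation of a phenol with an isocyanate; triethylamine activates the acidic phenol far more than the hindered secondary benzylic alcohol, so one equivalent of isocyanate should go to the phenol oxygen.

Step 3
Reactants: 4 racemic 4-(1-hydroxy-3-methylbutyl)-3-methoxyphenyl N-isopropylcarbamate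
Product: 8 racemic 4-(1-hydroxy-3-methylbutyl)-3-methoxy-2-(trimethylsilyl)phenyl N-isopropylcarbamate, via N,O-bis(trimethylsilyl) carbamate 5 (not isolated), via aryllithium 6 (not isolated), via tris(trimethylsilyl) compound 7 (not isolated)
Conditions: TMSOTf (2.2 equiv), TMEDA (2.4 equiv), Et2O, 0 °C → rt; TMEDA (2 equiv), n-BuLi (3.6 equiv), −78 °C; TMSCl (4 equiv), −78 °C → rt; aq. NaHSO4
Reagents that add atoms: chlorotrimethylsilane, C[Si](C)(C)Cl
Why: Directed ortho-metalation of an aryl N-isopropylcarbamate after in situ silylation of N–H and O–H; carbamate and methoxy group together direct lithiation to the carbon between them, chlorotrimethylsilane quenches the aryllithium, and the acidic work-up hydrolyses the N–Si and O–Si bonds while the C–Si bond stays.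

Step 4
Reactants: 8 racemic 4-(1-hydroxy-3-methylbutyl)-3-methoxy-2-(trimethylsilyl)phenyl N-isopropylcarbamate
Product: 10 racemic 4-(1-hydroxy-3-methylbutyl)-3-methoxy-2-(trimethylsilyl)phenyl trifluoromethanesulfonate, via phenol 9 (not isolated)
Conditions: Et2NH (1.5 equiv), DBU (1.5 equiv), MeCN, 40 °C; then PhNTf2 (1.5 equiv), rt
Reagents that add atoms: N-phenylbis(trifluoromethanesulfonimide), O=S(=O)(N(c1ccccc1)S(=O)(=O)C(F)(F)F)C(F)(F)F
Why: E1cB cleavage of the N-monoalkyl carbamate (the isocyanate is scavenged by diethylamine) frees the phenoxide, which the mild triflyl donor triflates in the same pot; the secondary alcohol is not triflated and the acid-sensitive para-hydroxybenzylic alcohol is never isolated.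

Step 5
Reactants: 10 racemic 4-(1-hydroxy-3-methylbutyl)-3-methoxy-2-(trimethylsilyl)phenyl trifluoromethanesulfonate
Product: 11 3-methoxy-4-(3-methylbutanoyl)-2-(trimethylsilyl)phenyl trifluoromethanesulfonate
Conditions: Dess–Martin periodinane (1.3 equiv), NaHCO3, CH2Cl2, 0 °C → rt
Reagents that add atoms: none
Why: Dess–Martin oxidation of a secondary benzylic alcohol under buffered, neutral conditions should leave the aryl triflate and the aryl–silicon bond untouched.

Step 6
Reactants: 11 3-methoxy-4-(3-methylbutanoyl)-2-(trimethylsilyl)phenyl trifluoromethanesulfonate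
Product: 12 (S)-4-(1-hydroxy-3-methylbutyl)-3-methoxy-2-(trimethylsilyl)phenyl trifluoromethanesulfonate
Conditions: (R)-2-methyl-CBS-oxazaborolidine [(R)-1-methyl-3,3-diphenyltetrahydro-1H,3H-pyrrolo[1,2-c][1,3,2]oxazaborole] (0.2 equiv), BH3·SMe2 (1.0 equiv), THF, −20 °C; MeOH
Reagents that add atoms: none
Why: Corey–Bakshi–Shibata reduction; with the (R)-catalyst hydride is delivered to the ketone face that gives the (S)-carbinol (aryl as the large group, the CH2 of the isobutyl chain as the small one), the same sense as (S)-1-phenylethanol from acetophenone.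

Step 7
Reactants: 12 (S)-4-(1-hydroxy-3-methylbutyl)-3-methoxy-2-(trimethylsilyl)phenyl trifluoromethanesulfonate
Product: 13 (S)-1-[2-methoxy-4-(trifluoromethanesulfonyloxy)-3-(trimethylsilyl)phenyl]-3-methylbutyl acetate
Conditions: Ac2O, pyridine, DMAP (cat.), CH2Cl2, rt
Reagents that add atoms: acetic anhydride, CC(=O)OC(C)=O
Why: DMAP-catalysed acetylation of a secondary alcohol; the C–O bond at the stereocentre is not broken, so the (S) configuration is kept.

Step 8
Reactants: 14 2-methoxy-4-methylphenol
Product: 15 2-hydroxy-3-methoxy-5-methylbenzaldehyde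
Conditions: MgCl2, Et3N, (CH2O)n, MeCN, reflux; 1 M HCl
Reagents that add atoms: paraformaldehyde (as formaldehyde), C=O
Why: Magnesium-mediated ortho-formylation of a phenol; the magnesium phenoxide directs hydroxymethylation to the only free ortho position (the para position carries the methyl group) and a second formaldehyde oxidises the benzylic alkoxide to the aldehyde.

Step 9
Reactants: 15 2-hydroxy-3-methoxy-5-methylbenzaldehyde
Product: 16 2,3-dihydroxy-5-methylbenzaldehyde
Conditions: BBr3 (2.5 equiv), CH2Cl2, −78 °C → rt; H2O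
Reagents that add atoms: none
Why: Lewis acid cleavage of an aryl methyl ether with BBr3, a standard conversion of ortho-vanillin-type aldehydes into catechol aldehydes.

Step 10
Reactants: 16 2,3-dihydroxy-5-methylbenzaldehyde
Product: 17 3-(allyloxy)-2-hydroxy-5-methylbenzaldehyde
Conditions: NaH (2.1 equiv), DMSO, rt; allyl bromide (1.0 equiv); aq. NH4Cl
Reagents that add atoms: allyl bromide, C=CCBr
Why: Williamson etherification of the dianion; the 2-oxide is delocalised into the ortho formyl group, so the more nucleophilic 3-oxide should take the single equivalent of allyl bromide.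

Step 11
Reactants: 17 3-(allyloxy)-2-hydroxy-5-methylbenzaldehyde
Product: 18 2-(allyloxy)-6-(1,3-dioxolan-2-yl)-4-methylphenol
Conditions: ethylene glycol (5 equiv), TsOH·H2O (cat.), benzene, reflux (Dean–Stark); Et3N quench
Reagents that add atoms: ethylene glycol, OCCO
Why: Acid-catalysed acetalisation with azeotropic removal of water; the allyl ether is inert to TsOH, and the dioxolane masks the aldehyde that would otherwise trap the aryl anion of step 12.

Step 12
Reactants: 18 2-(allyloxy)-6-(1,3-dioxolan-2-yl)-4-methylphenol; 13 (S)-1-[2-methoxy-4-(trifluoromethanesulfonyloxy)-3-(trimethylsilyl)phenyl]-3-methylbutyl acetate; 19 carbon dioxide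
Product: 23 (S)-3-(1-acetoxy-3-methylbutyl)-6-[2-(allyloxy)-6-(1,3-dioxolan-2-yl)-4-methylphenoxy]-2-methoxybenzoic acid, via caesium phenoxide 20 (not isolated), via aryne 21 (not isolated), via aryl caesium 22 (not isolated)
Conditions: 18 (1.5 equiv), CsOH·H2O (1.5 equiv), MeOH, rt; evaporate, PhMe azeotrope, vacuum; then 13 (1.0 equiv), CsF (3 equiv), 18-crown-6 (3 equiv), CO2 (1 atm), THF, 0 °C → rt; cold 0.1 M HCl to pH 3–4
Reagents that add atoms: none
Why: Proposed new method: fluoride attacks the silicon of 13 and triflate leaves, giving aryne 21 between C1 and C6 of ring A; phenoxide 20 adds at C6, the aryne carbon remote from the C2 methoxy group, so the negative charge of 22 sits at C1 beside the inductively withdrawing C–OMe carbon, and dissolved CO2 carboxylates this anion in the aprotic medium before it finds a proton. The closest known reaction types are the three-component coupling of arynes with amines and CO2 to anthranilic acids and the addition of phenoxides to arynes to give diaryl ethers. No ring is closed and no stereocentre is formed; the (S)-acetoxy centre is a spectator without an acidic O–H. The step needs regioselective O-attack, which the C2 methoxy group secures through the usual 3-alkoxyaryne bias, and C-carboxylation in preference to protonation or internal trapping, which is secured by the pre-dried phenoxide, by THF in place of acetonitrile, and by carrying the ring B aldehyde as a dioxolane and its second hydroxyl as an allyl ether. The 2,6-disubstituted phenoxide should bind CO2 only weakly and reversibly, so free phenoxide remains to capture the aryne.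

Step 13
Reactants: 23 (S)-3-(1-acetoxy-3-methylbutyl)-6-[2-(allyloxy)-6-(1,3-dioxolan-2-yl)-4-methylphenoxy]-2-methoxybenzoic acid
Product: 25 (S)-3-(1-acetoxy-3-methylbutyl)-6-(2-formyl-6-hydroxy-4-methylphenoxy)-2-methoxybenzoic acid, via phenol acetal 24 (not isolated)
Conditions: Pd(PPh3)4 (5 mol%), morpholine (10 equiv), THF, rt; then 1 M HCl (to pH 1), rt
Reagents that add atoms: none
Why: Tsuji–Trost deallylation (the zerovalent palladium catalyst ionises the allyl aryl ether and morpholine captures the allyl unit), then hydrolysis of the aryl dioxolane in dilute aqueous acid at room temperature, conditions under which the secondary benzylic acetate should persist.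

Step 14
Reactants: 25 (S)-3-(1-acetoxy-3-methylbutyl)-6-(2-formyl-6-hydroxy-4-methylphenoxy)-2-methoxybenzoic acid; 26 1-(triphenylphosphoranylidene)propan-2-one
Product: 27 (S)-3-(1-acetoxy-3-methylbutyl)-6-{2-hydroxy-4-methyl-6-[(E)-3-oxobut-1-en-1-yl]phenoxy}-2-methoxybenzoic acid
Conditions: 26 (2.5 equiv), THF, 60 °C
Reagents that add atoms: none
Why: Wittig olefination with a stabilised keto ylide, which reacts only with the aldehyde and should give the (E)-enone; the weakly basic ylide tolerates the free carboxylic acid and phenol.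

**Compound list**

1 | 4-hydroxy-2-methoxybenzaldehyde | COc1cc(O)ccc1C=O | starting material
2 | isobutylmagnesium bromide (2-methylpropylmagnesium bromide, ether solution) | CC(C)C[Mg]Br | starting material
3 | racemic 4-(1-hydroxy-3-methylbutyl)-3-methoxyphenol | COc1cc(O)ccc1C(O)CC(C)C | intermediate
4 | racemic 4-(1-hydroxy-3-methylbutyl)-3-methoxyphenyl N-isopropylcarbamate | COc1cc(OC(=O)NC(C)C)ccc1C(O)CC(C)C | intermediate
5 | racemic 3-methoxy-4-[3-methyl-1-(trimethylsilyloxy)butyl]phenyl N-isopropyl-N-(trimethylsilyl)carbamate | COc1cc(OC(=O)N(C(C)C)[Si](C)(C)C)ccc1C(O[Si](C)(C)C)CC(C)C | intermediate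
6 | aryllithium from 5, lithium on the ring carbon between the methoxy carbon and the carbamate carbon | COc1c([Li])c(OC(=O)N(C(C)C)[Si](C)(C)C)ccc1C(O[Si](C)(C)C)CC(C)C | intermediate
7 | racemic 3-methoxy-4-[3-methyl-1-(trimethylsilyloxy)butyl]-2-(trimethylsilyl)phenyl N-isopropyl-N-(trimethylsilyl)carbamate | COc1c([Si](C)(C)C)c(OC(=O)N(C(C)C)[Si](C)(C)C)ccc1C(O[Si](C)(C)C)CC(C)C | intermediate
8 | racemic 4-(1-hydroxy-3-methylbutyl)-3-methoxy-2-(trimethylsilyl)phenyl N-isopropylcarbamate | COc1c([Si](C)(C)C)c(OC(=O)NC(C)C)ccc1C(O)CC(C)C | intermediate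
9 | racemic 4-(1-hydroxy-3-methylbutyl)-3-methoxy-2-(trimethylsilyl)phenol (held as its DBU salt) | COc1c([Si](C)(C)C)c(O)ccc1C(O)CC(C)C | intermediate
10 | racemic 4-(1-hydroxy-3-methylbutyl)-3-methoxy-2-(trimethylsilyl)phenyl trifluoromethanesulfonate | COc1c([Si](C)(C)C)c(OS(=O)(=O)C(F)(F)F)ccc1C(O)CC(C)C | intermediate
11 | 3-methoxy-4-(3-methylbutanoyl)-2-(trimethylsilyl)phenyl trifluoromethanesulfonate | COc1c([Si](C)(C)C)c(OS(=O)(=O)C(F)(F)F)ccc1C(=O)CC(C)C | intermediate
12 | (S)-4-(1-hydroxy-3-methylbutyl)-3-methoxy-2-(trimethylsilyl)phenyl trifluoromethanesulfonate | COc1c([C@H](CC(C)C)O)ccc(OS(=O)(=O)C(F)(F)F)c1[Si](C)(C)C | intermediate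
13 | (S)-1-[2-methoxy-4-(trifluoromethanesulfonyloxy)-3-(trimethylsilyl)phenyl]-3-methylbutyl acetate | COc1c([C@H](CC(C)C)OC(C)=O)ccc(OS(=O)(=O)C(F)(F)F)c1[Si](C)(C)C | intermediate
14 | 2-methoxy-4-methylphenol (creosol) | COc1cc(C)ccc1O | starting material
15 | 2-hydroxy-3-methoxy-5-methylbenzaldehyde | COc1cc(C)cc(C=O)c1O | intermediate
16 | 2,3-dihydroxy-5-methylbenzaldehyde | Cc1cc(O)c(O)c(C=O)c1 | intermediate
17 | 3-(allyloxy)-2-hydroxy-5-methylbenzaldehyde | C=CCOc1cc(C)cc(C=O)c1O | intermediate
18 | 2-(allyloxy)-6-(1,3-dioxolan-2-yl)-4-methylphenol | C=CCOc1cc(C)cc(C2OCCO2)c1O | intermediate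
19 | carbon dioxide | O=C=O | starting material
20 | caesium 2-(allyloxy)-6-(1,3-dioxolan-2-yl)-4-methylphenoxide | C=CCOc1cc(C)cc(C2OCCO2)c1[O-].[Cs+] | intermediate
21 | (S)-1-(2-methoxy-3,4-didehydrophenyl)-3-methylbutyl acetate (ring A aryne, triple bond between the former silyl and triflate carbons) | COC1=C([C@H](CC(C)C)OC(C)=O)C=CC#C1 | intermediate
22 | aryl caesium adduct: caesium on ring A C1, between the methoxy carbon and the new aryloxy carbon | COc1c([C@H](CC(C)C)OC(C)=O)ccc(Oc2c(OCC=C)cc(C)cc2C3OCCO3)c1[Cs] | intermediate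
23 | (S)-3-(1-acetoxy-3-methylbutyl)-6-[2-(allyloxy)-6-(1,3-dioxolan-2-yl)-4-methylphenoxy]-2-methoxybenzoic acid | COc1c([C@H](CC(C)C)OC(C)=O)ccc(Oc2c(OCC=C)cc(C)cc2C3OCCO3)c1C(=O)O | intermediate
24 | (S)-3-(1-acetoxy-3-methylbutyl)-6-[2-(1,3-dioxolan-2-yl)-6-hydroxy-4-methylphenoxy]-2-methoxybenzoic acid | COc1c([C@H](CC(C)C)OC(C)=O)ccc(Oc2c(O)cc(C)cc2C3OCCO3)c1C(=O)O | intermediate
25 | (S)-3-(1-acetoxy-3-methylbutyl)-6-(2-formyl-6-hydroxy-4-methylphenoxy)-2-methoxybenzoic acid | COc1c([C@H](CC(C)C)OC(C)=O)ccc(Oc2c(O)cc(C)cc2C=O)c1C(=O)O | intermediate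
26 | 1-(triphenylphosphoranylidene)propan-2-one | CC(=O)C=P(c1ccccc1)(c1ccccc1)c1ccccc1 | starting material
27 | (S)-3-(1-acetoxy-3-methylbutyl)-6-{2-hydroxy-4-methyl-6-[(E)-3-oxobut-1-en-1-yl]phenoxy}-2-methoxybenzoic acid (CNP0281268.1) | COc1c([C@H](CC(C)C)OC(C)=O)ccc(Oc2c(O)cc(C)cc2/C=C/C(C)=O)c1C(=O)O | target

**Step count**

Total: 14 steps. Longest linear sequence: 10 steps (steps 1–7, then 12–14); the ring B branch is steps 8–11.

**Steps most likely to fail**

Step 12 (Proposed new method). The aryl anion may be protonated before it meets CO2, the phenoxide may be held back as its carbonate while fluoride or the product carboxylate consumes the aryne, or the phenoxide may slowly exchange with the acetate. The fallback makes the C6–O and C1–C bonds one after the other by known reactions; it sets out from 16 and 12 and returns at 25. Its second stage uses butyllithium, which an allyl ether would not survive, so ring B is carried as a methoxymethyl ether.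
- Compound 16 with NaH (2.1 equiv) and chloromethyl methyl ether should give 2-hydroxy-3-(methoxymethoxy)-5-methylbenzaldehyde F1.
- Ethylene glycol and pyridinium tosylate in refluxing benzene should convert this into 2-(1,3-dioxolan-2-yl)-6-(methoxymethoxy)-4-methylphenol F2.
- Generating the aryne from alcohol 12 with CsF in acetonitrile in the presence of F2 is the established O-arylation of phenols by arynes, the phenol O–H and the solvent supplying the proton. It should give (S)-1-{4-[2-(1,3-dioxolan-2-yl)-6-(methoxymethoxy)-4-methylphenoxy]-2-methoxyphenyl}-3-methylbutan-1-ol F3 with the same regiochemistry.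
- Directed ortho-metalation of F3 with n-BuLi/TMEDA in THF (−78 → −20 °C; the alkoxide forms first) should occur at the ring A carbon between the methoxy and aryloxy oxygens. A CO2 quench should then give (S)-6-[2-(1,3-dioxolan-2-yl)-6-(methoxymethoxy)-4-methylphenoxy]-3-(1-hydroxy-3-methylbutyl)-2-methoxybenzoic acid F4.
- Ac2O/pyridine/DMAP with aqueous work-up should give (S)-3-(1-acetoxy-3-methylbutyl)-6-[2-(1,3-dioxolan-2-yl)-6-(methoxymethoxy)-4-methylphenoxy]-2-methoxybenzoic acid F5.
- TMSOTf/2,2'-bipyridyl in CH2Cl2 followed by water should remove the methoxymethyl ether and the dioxolane without aqueous mineral acid, giving 25.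

Step 3. Silylation of N–H and O–H may be incomplete, so that the N-lithiated carbamate fragments to phenoxide and isocyanate, or the base may deprotonate the benzylic silyl ether and not the ring. The fallback uses a tertiary carbamate that needs no N-protection and lets the alcohol ride as its lithium alkoxide; it sets out from 1 and returns at 10.
- Diethylcarbamoyl chloride and K2CO3 in MeCN should give 4-formyl-3-methoxyphenyl N,N-diethylcarbamate F6.
- Addition of 2 at −78 °C should give racemic 4-(1-hydroxy-3-methylbutyl)-3-methoxyphenyl N,N-diethylcarbamate F7.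
- s-BuLi (2.3 equiv)/TMEDA in THF at −78 °C, chlorotrimethylsilane and a dilute acid work-up should give racemic 4-(1-hydroxy-3-methylbutyl)-3-methoxy-2-(trimethylsilyl)phenyl N,N-diethylcarbamate F8.
- Reductive cleavage of the hindered carbamate with Cp2Zr(H)Cl in THF should free phenol 9, which is triflated at once with PhNTf2/Et3N to 10.

Step 2. The isocyanate may also carbamoylate the secondary hydroxyl, or the acid-sensitive para-hydroxybenzylic alcohol may ionise and decompose on handling. The fallback removes the competing hydroxyl by oxidation; it sets out from 3 and returns at 4.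
- DDQ in dioxane should dehydrogenate the para-hydroxybenzylic alcohol to 1-(4-hydroxy-2-methoxyphenyl)-3-methylbutan-1-one F9.
- Isopropyl isocyanate/Et3N then has only the phenol to react with and should give 3-methoxy-4-(3-methylbutanoyl)phenyl N-isopropylcarbamate F10.
- BH3·SMe2 in THF at 0 °C should reduce the ketone to racemic 4.

**Further compounds**

F1 | step 12 | 2-hydroxy-3-(methoxymethoxy)-5-methylbenzaldehyde | COCOc1cc(C)cc(C=O)c1O
F2 | step 12 | 2-(1,3-dioxolan-2-yl)-6-(methoxymethoxy)-4-methylphenol | COCOc1cc(C)cc(C2OCCO2)c1O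
F3 | step 12 | (S)-1-{4-[2-(1,3-dioxolan-2-yl)-6-(methoxymethoxy)-4-methylphenoxy]-2-methoxyphenyl}-3-methylbutan-1-ol | COc1c([C@H](CC(C)C)O)ccc(Oc2c(OCOC)cc(C)cc2C3OCCO3)c1
F4 | step 12 | (S)-6-[2-(1,3-dioxolan-2-yl)-6-(methoxymethoxy)-4-methylphenoxy]-3-(1-hydroxy-3-methylbutyl)-2-methoxybenzoic acid | COc1c([C@H](CC(C)C)O)ccc(Oc2c(OCOC)cc(C)cc2C3OCCO3)c1C(=O)O
F5 | step 12 | (S)-3-(1-acetoxy-3-methylbutyl)-6-[2-(1,3-dioxolan-2-yl)-6-(methoxymethoxy)-4-methylphenoxy]-2-methoxybenzoic acid | COc1c([C@H](CC(C)C)OC(C)=O)ccc(Oc2c(OCOC)cc(C)cc2C3OCCO3)c1C(=O)O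
F6 | step 3 | 4-formyl-3-methoxyphenyl N,N-diethylcarbamate | CCN(CC)C(=O)Oc1ccc(C=O)c(OC)c1
F7 | step 3 | racemic 4-(1-hydroxy-3-methylbutyl)-3-methoxyphenyl N,N-diethylcarbamate | CCN(CC)C(=O)Oc1ccc(C(O)CC(C)C)c(OC)c1
F8 | step 3 | racemic 4-(1-hydroxy-3-methylbutyl)-3-methoxy-2-(trimethylsilyl)phenyl N,N-diethylcarbamate | CCN(CC)C(=O)Oc1ccc(C(O)CC(C)C)c(OC)c1[Si](C)(C)C
F9 | step 2 | 1-(4-hydroxy-2-methoxyphenyl)-3-methylbutan-1-one | COc1cc(O)ccc1C(=O)CC(C)C
F10 | step 2 | 3-methoxy-4-(3-methylbutanoyl)phenyl N-isopropylcarbamate | COc1cc(OC(=O)NC(C)C)ccc1C(=O)CC(C)C
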